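## Retrosynthetic overview

- The target 8‑hydroxyflavone comes from its 8‑O‑benzyl ether by hydrogenolysis. Ring C is closed last, through O1–C2, by I2/DMSO cyclisation of a 2'‑hydroxychalcone, itself made by MnO2 oxidation of the desilylated benzannulation product.
- Ring A is disconnected at C4a–C8a, C5–C6 and C8–C8a (Danheiser benzannulation). A 4‑benzyloxy‑2,3‑dimethoxycyclobutenone supplies C8a (with the future O1), C6, C7 and C8; a methoxyalkyne supplies C5 and C4a and already carries C4, C3, C2 and ring B.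
- Feature the plan rests on: ring A (C4a, C5, C6, C7, C8, C8a) is hexasubstituted, with oxygen on C5, C6, C7, C8 and C8a and carbon C4 on C4a. The ring construction delivers the five oxygens already told apart: methyl on C5–C7, benzyl on C8, and the only free OH on C8a, next to the C4a side chain where ring C must close.
- Order of rings: ring B is bought (in the cinnamaldehyde), ring A is built in step 5, ring C is closed in step 8.
- The cyclobutenone comes from dimethyl squarate (monoreduction, O‑benzylation); the alkyne from lithium methoxyacetylide and (E)‑3,4,5‑trimethoxycinnamaldehyde (addition, silylation).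

Key step: step 5

Remark: the target is achiral. The stereocentres of 2, 4, 8, 9, 14, 15 and 17 are formed racemic and are all erased before the end, so no stereocontrol is needed.

Remark: compounds 2, 8 and 9 are acid‑sensitive; base‑washed glassware and triethylamine‑deactivated silica are assumed.

## Route

Step 1
Reactants: 1 dimethyl squarate
Product: 2 racemic 4-hydroxy-2,3-dimethoxycyclobut-2-en-1-one
Conditions: LiAlH(OC(CH3)3)3 (1.05 equiv), THF, −78 → −20 °C; pH 7 buffer
Reagents that add atoms: none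
Why: 1,2‑Monoreduction of a squarate diester with a bulky, mild hydride should stop after one addition because the resulting vinylogous ester is far less electrophilic than the starting dione; the C4 centre forms racemic and is destroyed in step 5.

Step 2
Reactants: 2 racemic 4-hydroxy-2,3-dimethoxycyclobut-2-en-1-one; 3 benzyl bromide
Product: 4 racemic 4-(benzyloxy)-2,3-dimethoxycyclobut-2-en-1-one
Conditions: Ag2O, 4 Å molecular sieves, CH2Cl2, rt, dark
Reagents that add atoms: none
Why: Silver‑oxide‑assisted O‑alkylation (Purdie‑type Williamson etherification) should benzylate the secondary alcohol without soluble base or acid, the two conditions under which the hydroxycyclobutenone opens or loses methanol.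

Step 3
Reactants: 5 chloroacetaldehyde dimethyl acetal; 6 (E)-3,4,5-trimethoxycinnamaldehyde
Product: 8 racemic (E)-1-methoxy-5-(3,4,5-trimethoxyphenyl)pent-4-en-1-yn-3-ol, via lithium methoxyacetylide 7 (not isolated)
Conditions: LiNEt2 (from n-BuLi and Et2NH, 3 equiv per 5), THF, 0 °C; then 6, −78 → 0 °C; H2O
Reagents that add atoms: none
Why: Double elimination (loss of methanol and HCl) and deprotonation of the chloroacetal give the lithium alkoxyacetylide, which should add 1,2 to the enal carbonyl (acetylide addition); the carbinol centre forms racemic and later becomes the C4 ketone.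

Step 4
Reactants: 8 racemic (E)-1-methoxy-5-(3,4,5-trimethoxyphenyl)pent-4-en-1-yn-3-ol
Product: 9 racemic tert-butyl{[(E)-1-methoxy-5-(3,4,5-trimethoxyphenyl)pent-4-en-1-yn-3-yl]oxy}dimethylsilane
Conditions: TBSCl, imidazole, DMF, 0 °C → rt
Reagents that add atoms: tert-butyldimethylsilyl chloride, CC(C)(C)[Si](C)(C)Cl
Why: Standard imidazole‑mediated silylation under basic conditions should cap the carbinol, which prevents its acylation by the ketene in step 5 and suppresses the acid‑triggered Meyer–Schuster rearrangement of the alkoxy‑propargylic alcohol.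

Step 5
Reactants: 4 racemic 4-(benzyloxy)-2,3-dimethoxycyclobut-2-en-1-one; 9 racemic tert-butyl{[(E)-1-methoxy-5-(3,4,5-trimethoxyphenyl)pent-4-en-1-yn-3-yl]oxy}dimethylsilane (1.3 equiv)
Product: 14 racemic 6-(benzyloxy)-2-[(E)-1-(tert-butyldimethylsilyloxy)-3-(3,4,5-trimethoxyphenyl)allyl]-3,4,5-trimethoxyphenol, via vinylketene 10 (not isolated), via 4-vinylcyclobutenone 11 (not isolated), via dienylketene 12 (not isolated), via cyclohexadienone 13 (not isolated)
Conditions: toluene (degassed), 80–110 °C, sealed tube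
Reagents that add atoms: none
Why: Heating should open cyclobutenone 4 by four‑electron electrocyclic ring opening, the benzyloxy group turning outward, to vinylketene 10, whose ketene C=C adds the ynol ether in a (2+2) cycloaddition to give 4‑vinylcyclobutenone 11; this opens again (methoxy outward, vinyl inward) to dienylketene 12, which closes to cyclohexadienone 13 and tautomerises to phenol 14. This is the Danheiser benzannulation, established for cyclobutenones with alkoxyalkynes (it gives 3‑alkoxyphenols); a cyclobutenone carrying three oxygen substituents is an untried member of that class, though donor groups at C4 and on the ring double bond are known to ease the ring opening. Ring A is closed by the thermal disrotatory six‑electron electrocyclisation that forms C8–C8a, after the cycloaddition has formed C4a–C8a and C5–C6. No new stereocentre results: the C4 centre of 4 and the quaternary centre of 11 become sp2 and the carbinol centre of 9 is carried through racemic. Regiochemistry follows from the polarity of the ynol ether, whose nucleophilic carbon (the one bearing the side chain) attacks the ketene carbonyl carbon and so becomes C4a next to the phenol while the methoxy carbon becomes C5; chemoselectivity for the triple bond over the styrene double bond rests on the much higher reactivity of the electron‑rich alkyne toward ketenes. A methoxyalkyne cannot lose an alkene by retro‑ene fragmentation at this temperature, and the silyl ether keeps the carbinol from being acylated by the ketene.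

Step 6
Reactants: 14 racemic 6-(benzyloxy)-2-[(E)-1-(tert-butyldimethylsilyloxy)-3-(3,4,5-trimethoxyphenyl)allyl]-3,4,5-trimethoxyphenol
Product: 15 racemic 6-(benzyloxy)-2-[(E)-1-hydroxy-3-(3,4,5-trimethoxyphenyl)allyl]-3,4,5-trimethoxyphenol
Conditions: TBAF (2.2 equiv), THF, 0 °C; pH 7 buffer
Reagents that add atoms: none
Why: Fluoride‑mediated desilylation should free the carbinol under non‑acidic conditions, which matters because this benzylic and allylic alcohol on an electron‑rich ring ionises readily in acid.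

Step 7
Reactants: 15 racemic 6-(benzyloxy)-2-[(E)-1-hydroxy-3-(3,4,5-trimethoxyphenyl)allyl]-3,4,5-trimethoxyphenol
Product: 16 (E)-1-[3-(benzyloxy)-2-hydroxy-4,5,6-trimethoxyphenyl]-3-(3,4,5-trimethoxyphenyl)prop-2-en-1-one
Conditions: activated MnO2 (excess), CH2Cl2, rt
Reagents that add atoms: none
Why: Heterogeneous MnO2 oxidation is selective for allylic and benzylic alcohols and should give the conjugated, hydrogen‑bonded 2'‑hydroxychalcone while leaving the ethers untouched.

Step 8
Reactants: 16 (E)-1-[3-(benzyloxy)-2-hydroxy-4,5,6-trimethoxyphenyl]-3-(3,4,5-trimethoxyphenyl)prop-2-en-1-one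
Product: 18 8-(benzyloxy)-5,6,7-trimethoxy-2-(3,4,5-trimethoxyphenyl)-4H-chromen-4-one, via flavanone 17 (not isolated)
Conditions: I2 (10 mol %), DMSO, 120 °C; aq. Na2S2O3
Reagents that add atoms: none
Why: Iodine/DMSO oxidative cyclisation of 2'‑hydroxychalcones should close ring C by 6‑endo‑trig oxa‑Michael addition of the C2' phenol (O1–C2) and then dehydrogenate C2–C3 by iodination and loss of HI, with DMSO regenerating I2; ring A has no free position to iodinate.

Step 9
Reactants: 18 8-(benzyloxy)-5,6,7-trimethoxy-2-(3,4,5-trimethoxyphenyl)-4H-chromen-4-one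
Product: 19 8-hydroxy-5,6,7-trimethoxy-2-(3,4,5-trimethoxyphenyl)-4H-chromen-4-one (8-hydroxy-5,6,7,3',4',5'-hexamethoxyflavone)
Conditions: H2 (1 atm), 10% Pd/C (palladium on carbon), EtOAc–MeOH, rt
Reagents that add atoms: none
Why: Catalytic hydrogenolysis should cleave the benzyl aryl ether selectively, since methyl ethers are inert and the C2–C3 double bond of a flavone is reduced far more slowly, provided the reaction is stopped after one equivalent of hydrogen.

## Compound list

1 | dimethyl squarate (3,4-dimethoxycyclobut-3-ene-1,2-dione) | COC1=C(OC)C(=O)C1=O | starting material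
2 | racemic 4-hydroxy-2,3-dimethoxycyclobut-2-en-1-one | O=C1C(OC)=C(OC)C1O | intermediate
3 | benzyl bromide | BrCc1ccccc1 | starting material
4 | racemic 4-(benzyloxy)-2,3-dimethoxycyclobut-2-en-1-one | O=C1C(OC)=C(OC)C1OCc1ccccc1 | intermediate
5 | chloroacetaldehyde dimethyl acetal (2-chloro-1,1-dimethoxyethane) | COC(CCl)OC | starting material
6 | (E)-3,4,5-trimethoxycinnamaldehyde | O=C/C=C/c1cc(OC)c(OC)c(OC)c1 | starting material
7 | lithium methoxyacetylide (not isolated) | [Li]C#COC | intermediate
8 | racemic (E)-1-methoxy-5-(3,4,5-trimethoxyphenyl)pent-4-en-1-yn-3-ol | COC#CC(O)/C=C/c1cc(OC)c(OC)c(OC)c1 | intermediate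
9 | racemic tert-butyl{[(E)-1-methoxy-5-(3,4,5-trimethoxyphenyl)pent-4-en-1-yn-3-yl]oxy}dimethylsilane | COC#CC(O[Si](C)(C)C(C)(C)C)/C=C/c1cc(OC)c(OC)c(OC)c1 | intermediate
10 | vinylketene (Z)-4-(benzyloxy)-2,3-dimethoxybuta-1,3-dien-1-one (not isolated) | O=C=C(OC)/C(OC)=C/OCc1ccccc1 | intermediate
11 | 4-vinylcyclobutenone 4-[(Z)-2-(benzyloxy)-1-methoxyethenyl]-2-[(E)-1-(tert-butyldimethylsilyloxy)-3-(3,4,5-trimethoxyphenyl)allyl]-3,4-dimethoxycyclobut-2-en-1-one, mixture of diastereomers (not isolated) | O=C1C(C(O[Si](C)(C)C(C)(C)C)/C=C/c2cc(OC)c(OC)c(OC)c2)=C(OC)C1(OC)/C(OC)=C/OCc1ccccc1 | intermediate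
12 | dienylketene (3Z,5Z)-6-(benzyloxy)-2-[(E)-1-(tert-butyldimethylsilyloxy)-3-(3,4,5-trimethoxyphenyl)allyl]-3,4,5-trimethoxyhexa-1,3,5-trien-1-one (not isolated) | O=C=C(C(O[Si](C)(C)C(C)(C)C)/C=C/c1cc(OC)c(OC)c(OC)c1)/C(OC)=C(OC)\C(OC)=C\OCc1ccccc1 | intermediate
13 | cyclohexadienone 6-(benzyloxy)-2-[(E)-1-(tert-butyldimethylsilyloxy)-3-(3,4,5-trimethoxyphenyl)allyl]-3,4,5-trimethoxycyclohexa-2,4-dien-1-one, mixture of diastereomers (not isolated) | O=C1C(C(O[Si](C)(C)C(C)(C)C)/C=C/c2cc(OC)c(OC)c(OC)c2)=C(OC)C(OC)=C(OC)C1OCc1ccccc1 | intermediate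
14 | racemic 6-(benzyloxy)-2-[(E)-1-(tert-butyldimethylsilyloxy)-3-(3,4,5-trimethoxyphenyl)allyl]-3,4,5-trimethoxyphenol | Oc1c(OCc2ccccc2)c(OC)c(OC)c(OC)c1C(O[Si](C)(C)C(C)(C)C)/C=C/c1cc(OC)c(OC)c(OC)c1 | intermediate
15 | racemic 6-(benzyloxy)-2-[(E)-1-hydroxy-3-(3,4,5-trimethoxyphenyl)allyl]-3,4,5-trimethoxyphenol | Oc1c(OCc2ccccc2)c(OC)c(OC)c(OC)c1C(O)/C=C/c1cc(OC)c(OC)c(OC)c1 | intermediate
16 | (E)-1-[3-(benzyloxy)-2-hydroxy-4,5,6-trimethoxyphenyl]-3-(3,4,5-trimethoxyphenyl)prop-2-en-1-one | O=C(/C=C/c1cc(OC)c(OC)c(OC)c1)c1c(O)c(OCc2ccccc2)c(OC)c(OC)c1OC | intermediate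
17 | flavanone, racemic 8-(benzyloxy)-5,6,7-trimethoxy-2-(3,4,5-trimethoxyphenyl)chroman-4-one (not isolated) | COc1cc(C2CC(=O)c3c(OC)c(OC)c(OC)c(OCc4ccccc4)c3O2)cc(OC)c1OC | intermediate
18 | 8-(benzyloxy)-5,6,7-trimethoxy-2-(3,4,5-trimethoxyphenyl)-4H-chromen-4-one | COc1cc(-c2cc(=O)c3c(OC)c(OC)c(OC)c(OCc4ccccc4)c3o2)cc(OC)c1OC | intermediate
19 | 8-hydroxy-5,6,7-trimethoxy-2-(3,4,5-trimethoxyphenyl)-4H-chromen-4-one (8-hydroxy-5,6,7,3',4',5'-hexamethoxyflavone) | COc1cc(-c2cc(=O)c3c(OC)c(OC)c(OC)c(O)c3o2)cc(OC)c1OC | target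

## Step count and risks

Total step count: 9. Longest linear sequence: 7 steps (steps 1, 2, 5, 6, 7, 8, 9, or equally steps 3, 4, 5, 6, 7, 8, 9).

**Risk 1, step 5 (benzannulation).** The heavily oxygenated vinylketene may reclose or dimerise faster than the hindered internal ynol ether intercepts it. The ketene may also acylate the phenol as it forms, and on long heating silanol may be lost from the product next to the free phenol.

Fallback (known chemistry; ring A is taken from an arene instead of being built): it sets out from aldehyde 6 and benzyl bromide 3 and comes back at chalcone 16.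
- Aldehyde 6 is oxidised under Pinnick conditions (NaClO2, NaH2PO4, 2‑methylbut‑2‑ene, t‑BuOH–H2O) to (E)-3,4,5-trimethoxycinnamic acid F1.
- F1 is converted with (COCl)2 and catalytic DMF into (E)-3,4,5-trimethoxycinnamoyl chloride F2.
- Separately, purchased 3,4,5‑trimethoxyphenol is ortho‑oxygenated with IBX (DMF, rt) to 3,4,5-trimethoxy-1,2-benzoquinone F3, which is reduced in the same flask with Na2S2O4 to 3,4,5-trimethoxybenzene-1,2-diol F4.
- Friedel–Crafts/Fries acylation of F4 with F2 in BF3·OEt2 at 80 °C can only take place at the single free ring carbon and should give (E)-1-(2,3-dihydroxy-4,5,6-trimethoxyphenyl)-3-(3,4,5-trimethoxyphenyl)prop-2-en-1-one F5.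
- Through the dianion of F5 (2 equiv NaH, DMF, 0 °C) the non‑chelated 3'‑oxygen is benzylated with one equivalent of 3, which should give 16.

**Risk 2, step 2 (O‑benzylation).** The strained α‑hydroxy ketone may open or decompose, or lose methanol by ionisation at C4, while the slow alkylation of a hindered, weakly nucleophilic alcohol is still in progress.

Fallback (C8–O carried as a methoxymethyl ether, put on with a far more reactive electrophile and removed by acid at the end): it sets out from 2 and comes back at target 19.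
- 2 is treated with chloromethyl methyl ether and iPr2NEt (CH2Cl2, 0 °C) to give 2,3-dimethoxy-4-(methoxymethoxy)cyclobut-2-en-1-one F6.
- Benzannulation of F6 with 9 as in step 5 should give 2-[(E)-1-(tert-butyldimethylsilyloxy)-3-(3,4,5-trimethoxyphenyl)allyl]-3,4,5-trimethoxy-6-(methoxymethoxy)phenol F7.
- TBAF gives 2-[(E)-1-hydroxy-3-(3,4,5-trimethoxyphenyl)allyl]-3,4,5-trimethoxy-6-(methoxymethoxy)phenol F8.
- MnO2 gives (E)-1-[2-hydroxy-4,5,6-trimethoxy-3-(methoxymethoxy)phenyl]-3-(3,4,5-trimethoxyphenyl)prop-2-en-1-one F9.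
- I2/DMSO gives 5,6,7-trimethoxy-8-(methoxymethoxy)-2-(3,4,5-trimethoxyphenyl)-4H-chromen-4-one F10; any acetal cleaved in this step already gives 19.
- HCl in MeOH at 50 °C removes the acetal and should give 19.

**Risk 3, step 7 (oxidation beside a free phenol).** The free pentaoxygenated phenol may be over‑oxidised (oxidative demethylation or coupling) in competition with the alcohol oxidation. In steps 6 and 7 the carbinol may also ionise and close onto the neighbouring phenol oxygen.

Fallback (the phenol is masked before the carbinol is freed): it sets out from 14 and comes back at 16.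
- 14 is treated with chloromethyl methyl ether and iPr2NEt to give tert-butyl{[(E)-1-[3-(benzyloxy)-4,5,6-trimethoxy-2-(methoxymethoxy)phenyl]-3-(3,4,5-trimethoxyphenyl)allyl]oxy}dimethylsilane F11.
- TBAF gives (E)-1-[3-(benzyloxy)-4,5,6-trimethoxy-2-(methoxymethoxy)phenyl]-3-(3,4,5-trimethoxyphenyl)prop-2-en-1-ol F12.
- MnO2 (or Dess–Martin periodinane with NaHCO3, now that no free phenol is present) gives (E)-1-[3-(benzyloxy)-4,5,6-trimethoxy-2-(methoxymethoxy)phenyl]-3-(3,4,5-trimethoxyphenyl)prop-2-en-1-one F13.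
- HCl in MeOH at rt removes the acetal and should give 16.

Further compounds
F1 | step 5 | (E)-3,4,5-trimethoxycinnamic acid | OC(=O)/C=C/c1cc(OC)c(OC)c(OC)c1
F2 | step 5 | (E)-3,4,5-trimethoxycinnamoyl chloride | ClC(=O)/C=C/c1cc(OC)c(OC)c(OC)c1
F3 | step 5 | 3,4,5-trimethoxy-1,2-benzoquinone (3,4,5-trimethoxycyclohexa-3,5-diene-1,2-dione) | O=C1C(=O)C(OC)=C(OC)C(OC)=C1
F4 | step 5 | 3,4,5-trimethoxybenzene-1,2-diol | Oc1cc(OC)c(OC)c(OC)c1O
F5 | step 5 | (E)-1-(2,3-dihydroxy-4,5,6-trimethoxyphenyl)-3-(3,4,5-trimethoxyphenyl)prop-2-en-1-one | O=C(/C=C/c1cc(OC)c(OC)c(OC)c1)c1c(O)c(O)c(OC)c(OC)c1OC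
F6 | step 2 | racemic 2,3-dimethoxy-4-(methoxymethoxy)cyclobut-2-en-1-one | O=C1C(OC)=C(OC)C1OCOC
F7 | step 2 | racemic 2-[(E)-1-(tert-butyldimethylsilyloxy)-3-(3,4,5-trimethoxyphenyl)allyl]-3,4,5-trimethoxy-6-(methoxymethoxy)phenol | Oc1c(OCOC)c(OC)c(OC)c(OC)c1C(O[Si](C)(C)C(C)(C)C)/C=C/c1cc(OC)c(OC)c(OC)c1
F8 | step 2 | racemic 2-[(E)-1-hydroxy-3-(3,4,5-trimethoxyphenyl)allyl]-3,4,5-trimethoxy-6-(methoxymethoxy)phenol | Oc1c(OCOC)c(OC)c(OC)c(OC)c1C(O)/C=C/c1cc(OC)c(OC)c(OC)c1
F9 | step 2 | (E)-1-[2-hydroxy-4,5,6-trimethoxy-3-(methoxymethoxy)phenyl]-3-(3,4,5-trimethoxyphenyl)prop-2-en-1-one | O=C(/C=C/c1cc(OC)c(OC)c(OC)c1)c1c(O)c(OCOC)c(OC)c(OC)c1OC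
F10 | step 2 | 5,6,7-trimethoxy-8-(methoxymethoxy)-2-(3,4,5-trimethoxyphenyl)-4H-chromen-4-one | COCOc1c(OC)c(OC)c(OC)c2c(=O)cc(-c3cc(OC)c(OC)c(OC)c3)oc12
F11 | step 7 | racemic tert-butyl{[(E)-1-[3-(benzyloxy)-4,5,6-trimethoxy-2-(methoxymethoxy)phenyl]-3-(3,4,5-trimethoxyphenyl)allyl]oxy}dimethylsilane | COCOc1c(OCc2ccccc2)c(OC)c(OC)c(OC)c1C(O[Si](C)(C)C(C)(C)C)/C=C/c1cc(OC)c(OC)c(OC)c1
F12 | step 7 | racemic (E)-1-[3-(benzyloxy)-4,5,6-trimethoxy-2-(methoxymethoxy)phenyl]-3-(3,4,5-trimethoxyphenyl)prop-2-en-1-ol | COCOc1c(OCc2ccccc2)c(OC)c(OC)c(OC)c1C(O)/C=C/c1cc(OC)c(OC)c(OC)c1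
F13 | step 7 | (E)-1-[3-(benzyloxy)-4,5,6-trimethoxy-2-(methoxymethoxy)phenyl]-3-(3,4,5-trimethoxyphenyl)prop-2-en-1-one | O=C(/C=C/c1cc(OC)c(OC)c(OC)c1)c1c(OCOC)c(OCc2ccccc2)c(OC)c(OC)c1OC
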